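**Retrosynthetic overview**
1. Target 21 ⇐ carbinol 20 by oxidation of C15–OH, done last so the epimerisable C14 never sees base as a ketone.
2. 20 ⇐ cyclohexenone 18 by photochemical [σ2a+π2a] (type A) ring contraction; this forms the cyclopropane and cyclopentanone and is the C9-oxo version of the biogenetic cyclohexadiene → bicyclo[3.1.0]hexene step.
3. 18 ⇐ ethylpyrone 16 + β-methoxy trienone 11 by addition–elimination, then oxyanion-accelerated disrotatory 6π electrocyclisation of the resulting 9-oxido tetraene (carbocycle formed here, C9 oxygen already in place).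
4. 11 ⇐ enal 7 + phosphonate 10 (HWE); 7 ⇐ propanal (crotylboration, cross-metathesis); 16 ⇐ triketide 14.
5. Ring order: pyrone, then cyclohexenone, then bicyclo[3.1.0]hexanone.

Assumptions: the target is taken exactly as drawn (crispatone skeleton; biogenetic numbering: pyrone C1–C5 with OMe on C1, C6 = cyclopropane carbon bearing the pyrone, C7, C8, C9 = ring C=O, C10, C11, side chain C12–C17 with C15 = C=O); 8 is bought (otherwise two steps from pentan-3-one); enolates, alkoxides and other conjugate acids/bases of numbered compounds are not numbered separately.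

**Step 1**
Reactants: 1 propanal; 2 cis-2-butene
Product: 5 (3R,4R)-4-methylhex-5-en-3-ol, via crotylborane 3 (not isolated), via borinate ester 4 (not isolated)
Conditions: 2, KOtBu, n-BuLi, THF, −78 to −45 °C; (−)-Ipc2BOMe, −78 °C; BF3·OEt2; 1, −78 °C; NaOH, H2O2
Reagents that add atoms: none
Why: Brown crotylboration, in which the (Z)-crotylborane reacts through a closed chair transition state to give the syn adduct and the isopinocampheyl ligands from (+)-α-pinene select the aldehyde face that gives (3R,4R); C4 is the future C14 stereocentre and C3 is oxidised in step 10.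

**Step 2**
Reactants: 5 (3R,4R)-4-methylhex-5-en-3-ol; 6 methacrolein
Product: 7 (2E,4R,5R)-5-hydroxy-2,4-dimethylhept-2-enal
Conditions: second-generation Hoveyda–Grubbs catalyst (5 mol%), 6 (6 equiv), CH2Cl2, 40 °C
Reagents that add atoms: none
Why: Olefin cross-metathesis of a monosubstituted alkene with excess 1,1-disubstituted electron-poor methacrolein (which does not homodimerise) gives the thermodynamic (E)-trisubstituted enal without touching the two stereocentres.

**Step 3**
Reactants: 8 (E)-1-methoxy-2-methylpent-1-en-3-one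
Product: 10 diethyl [(4E)-5-methoxy-4-methyl-3-oxopent-4-en-2-yl]phosphonate, via phosphonite 9 (not isolated)
Conditions: LiN(iPr)2, THF, −78 °C; ClP(OEt)2, −78 to 0 °C; H2O2 (30% aq.), 0 °C
Reagents that add atoms: diethyl chlorophosphite, CCOP(Cl)OCC; hydrogen peroxide, OO
Why: The kinetic α'-lithium enolate of the vinylogous ester reacts at carbon with the soft trivalent phosphorus chloride and the β-keto phosphonite is oxidised in the flask (enolate C-phosphinylation–oxidation route to β-ketophosphonates); the phosphorus-bearing carbon is racemic and is destroyed in step 4.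

**Step 4**
Reactants: 7 (2E,4R,5R)-5-hydroxy-2,4-dimethylhept-2-enal; 10 diethyl [(4E)-5-methoxy-4-methyl-3-oxopent-4-en-2-yl]phosphonate
Product: 11 (1E,4E,6E,8R,9R)-9-hydroxy-1-methoxy-2,4,6,8-tetramethylundeca-1,4,6-trien-3-one
Conditions: LiCl, DBU, MeCN, 0 to 23 °C
Reagents that add atoms: none
Why: Horner–Wadsworth–Emmons olefination under Masamune–Roush conditions, mild enough for the free alcohol, the γ-stereocentre of 7 and the vinylogous ester, gives the (E)-trisubstituted enone; no stereocentre is formed.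

**Step 5**
Reactants: 12 ethyl 2-methyl-3-oxopentanoate; 13 N-methoxy-N-methylpropanamide
Product: 14 ethyl 2,4-dimethyl-3,5-dioxoheptanoate
Conditions: NaH, THF, 0 °C; n-BuLi, 0 °C; 13, 0 to 23 °C; aq. HCl
Reagents that add atoms: none
Why: Huckin–Weiler dianion acylation, in which the more basic γ-carbanion attacks the Weinreb amide and the chelated tetrahedral intermediate prevents over-addition; both stereocentres are enolisable and disappear in step 6.

**Step 6**
Reactants: 14 ethyl 2,4-dimethyl-3,5-dioxoheptanoate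
Product: 15 6-ethyl-4-hydroxy-3,5-dimethyl-2H-pyran-2-one
Conditions: DBU, toluene, 80 °C
Reagents that add atoms: none
Why: Base-mediated enol-lactonisation of the 3,5-diketo ester (the C5 enolate oxygen attacks the ester with loss of ethanol) and tautomerisation give the 4-hydroxy-2-pyrone; no stereocentre remains.

**Step 7**
Reactants: 15 6-ethyl-4-hydroxy-3,5-dimethyl-2H-pyran-2-one
Product: 16 6-ethyl-2-methoxy-3,5-dimethyl-4H-pyran-4-one
Conditions: MeOTf, CH2Cl2, 23 °C; aq. NaHCO3
Reagents that add atoms: methyl trifluoromethanesulfonate, COS(=O)(=O)C(F)(F)F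
Why: O-Methylation of the neutral hydroxypyrone with a hard alkylating agent occurs at the lactone carbonyl oxygen and loss of the hydroxyl proton gives the 2-methoxy-4-pyrone rather than the 4-methoxy-2-pyrone favoured under basic conditions; no stereocentre.

**Step 8**
Reactants: 16 6-ethyl-2-methoxy-3,5-dimethyl-4H-pyran-4-one; 11 (1E,4E,6E,8R,9R)-9-hydroxy-1-methoxy-2,4,6,8-tetramethylundeca-1,4,6-trien-3-one
Product: 18 (4R,5R,6R)-5-[(2E,4R,5R)-5-hydroxy-4-methylhept-2-en-2-yl]-4-(6-methoxy-3,5-dimethyl-4-oxo-4H-pyran-2-yl)-2,4,6-trimethylcyclohex-2-en-1-one, via open-chain dienone 17 (not isolated)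
Conditions: 16 (1.3 equiv), LiN(SiMe3)2 (1.3 equiv), THF, −78 °C; 11 pre-treated with LiN(SiMe3)2 (1.0 equiv), −78 to 23 °C, 12 h; aq. NH4Cl; chromatography
Reagents that add atoms: none
Why: Proposed new method: the lithiated ethylpyrone (a soft, pyrone-stabilised vinylogous enolate) adds at the unhindered methoxy-bearing terminus of 11 and expels methoxide (attack on the dienone arm is reversible and unproductive), the base present then removes the doubly activated C6–H of 17, and the resulting 9-oxido tetraene closes C6–C11 by an oxyanion-accelerated thermal disrotatory 6π electrocyclisation, the ring-forming event of the biosynthesis run at the C9-oxo level (closest known reactions: enolate addition–elimination on β-alkoxy enones and the low-temperature 6π closure of 3-oxidohexatrienes to cyclohexenones); the (E)-C10=C11 bond and the pyrone turned outward at C6 (methyl inward) put pyrone and side chain cis, the lithium alkoxide at C15 protects C14–H from vinylogous deprotonation, and because C14/C15 are too remote to bias the ring face, 18 and its ring-antipodal diastereomer are expected about 1:1 and are separated by chromatography (C10 is obtained as an epimer mixture, expected mainly 10,11-cis as drawn, and is corrected in step 9).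

**Step 9**
Reactants: 18 (4R,5R,6R)-cyclohexenone
Product: 20 6-{(1S,3S,4R,5S,6S)-4-[(2E,4R,5R)-5-hydroxy-4-methylhept-2-en-2-yl]-1,3,6-trimethyl-2-oxobicyclo[3.1.0]hexan-6-yl}-2-methoxy-3,5-dimethyl-4H-pyran-4-one, via 10-epi ketone 19 (not isolated)
Conditions: hν (350 nm, Pyrex), degassed t-BuOH, 23 °C, to about 70% conversion; then KOtBu (0.2 equiv), 23 °C
Reagents that add atoms: none
Why: Type A (lumiketone) photorearrangement of a 4,4-disubstituted cyclohex-2-enone from its twisted triplet is a [σ2a+π2a] shift (C11 from C6 to C7, C6 to C8) that mirrors the biogenetic cyclohexadiene → bicyclo[3.1.0]hexene step, is stereospecific with inversion at C6 and should take place on the less hindered face (that of C6–Me and C11–H) to give exo-pyrone, endo-methyl and the side chain anti to the cyclopropane, after which KOtBu equilibrates the enolisable C10 to the 10,11-trans arrangement, expected to be the more stable one.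

**Step 10**
Reactants: 20 (15R)-carbinol
Product: 21 2-methoxy-3,5-dimethyl-6-{(1S,3S,4R,5S,6S)-1,3,6-trimethyl-4-[(2E,4R)-4-methyl-5-oxohept-2-en-2-yl]-2-oxobicyclo[3.1.0]hexan-6-yl}-4H-pyran-4-one
Conditions: Dess–Martin periodinane, NaHCO3, CH2Cl2, 0 °C
Reagents that add atoms: none
Why: Dess–Martin oxidation under bicarbonate buffer converts the C15 carbinol into the ethyl ketone without enolising the adjacent β,γ-unsaturated C14 stereocentre (set in step 1) or touching the ring ketone, pyrone or alkene.

**Compound list**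
1 | propanal | CCC=O | starting material
2 | cis-2-butene | C/C=C\C | starting material
3 | (Z)-crotylbis(isopinocampheyl)borane, Ipc from (+)-α-pinene | C/C=C\CB([C@@H]1C[C@@H]2C[C@H]([C@H]1C)C2(C)C)[C@@H]1C[C@@H]2C[C@H]([C@H]1C)C2(C)C | intermediate
4 | bis(isopinocampheyl)borinate ester of 5 | CC[C@@H](OB([C@@H]1C[C@@H]2C[C@H]([C@H]1C)C2(C)C)[C@@H]1C[C@@H]2C[C@H]([C@H]1C)C2(C)C)[C@H](C)C=C | intermediate
5 | (3R,4R)-4-methylhex-5-en-3-ol | CC[C@@H](O)[C@H](C)C=C | intermediate
6 | methacrolein (2-methylprop-2-enal) | CC(=C)C=O | starting material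
7 | (2E,4R,5R)-5-hydroxy-2,4-dimethylhept-2-enal | CC[C@@H](O)[C@H](C)/C=C(\C)C=O | intermediate
8 | (E)-1-methoxy-2-methylpent-1-en-3-one | CCC(=O)/C(C)=C/OC | starting material
9 | diethyl [(4E)-5-methoxy-4-methyl-3-oxopent-4-en-2-yl]phosphonite (racemic) | CCOP(OCC)C(C)C(=O)/C(C)=C/OC | intermediate
10 | diethyl [(4E)-5-methoxy-4-methyl-3-oxopent-4-en-2-yl]phosphonate (racemic) | CCOP(=O)(OCC)C(C)C(=O)/C(C)=C/OC | intermediate
11 | (1E,4E,6E,8R,9R)-9-hydroxy-1-methoxy-2,4,6,8-tetramethylundeca-1,4,6-trien-3-one | CC[C@@H](O)[C@H](C)/C=C(\C)/C=C(\C)C(=O)/C(C)=C/OC | intermediate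
12 | ethyl 2-methyl-3-oxopentanoate (racemic) | CCC(=O)C(C)C(=O)OCC | starting material
13 | N-methoxy-N-methylpropanamide | CCC(=O)N(C)OC | starting material
14 | ethyl 2,4-dimethyl-3,5-dioxoheptanoate (stereoisomer mixture) | CCC(=O)C(C)C(=O)C(C)C(=O)OCC | intermediate
15 | 6-ethyl-4-hydroxy-3,5-dimethyl-2H-pyran-2-one | CCc1oc(=O)c(C)c(O)c1C | intermediate
16 | 6-ethyl-2-methoxy-3,5-dimethyl-4H-pyran-4-one | CCc1oc(OC)c(C)c(=O)c1C | intermediate
17 | 6-[(3E,6E,8E,10R,11R)-11-hydroxy-4,6,8,10-tetramethyl-5-oxotrideca-3,6,8-trien-2-yl]-2-methoxy-3,5-dimethyl-4H-pyran-4-one (C6 undefined, lost on deprotonation) | CC[C@@H](O)[C@H](C)/C=C(\C)/C=C(\C)C(=O)/C(C)=C/C(C)c1oc(OC)c(C)c(=O)c1C | intermediate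
18 | (4R,5R,6R)-5-[(2E,4R,5R)-5-hydroxy-4-methylhept-2-en-2-yl]-4-(6-methoxy-3,5-dimethyl-4-oxo-4H-pyran-2-yl)-2,4,6-trimethylcyclohex-2-en-1-one (pyrone cis to side chain; C10 epimer drawn is 10,11-cis) | CC[C@@H](O)[C@H](C)/C=C(\C)[C@H]1[C@@H](C)C(=O)C(C)=C[C@@]1(C)c1oc(OC)c(C)c(=O)c1C | intermediate
19 | 6-{(1S,3R,4R,5S,6S)-4-[(2E,4R,5R)-5-hydroxy-4-methylhept-2-en-2-yl]-1,3,6-trimethyl-2-oxobicyclo[3.1.0]hexan-6-yl}-2-methoxy-3,5-dimethyl-4H-pyran-4-one (10-epimer of 20) | CC[C@@H](O)[C@H](C)/C=C(\C)[C@H]1[C@@H](C)C(=O)[C@@]2(C)[C@@H]1[C@]2(C)c1oc(OC)c(C)c(=O)c1C | intermediate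
20 | 6-{(1S,3S,4R,5S,6S)-4-[(2E,4R,5R)-5-hydroxy-4-methylhept-2-en-2-yl]-1,3,6-trimethyl-2-oxobicyclo[3.1.0]hexan-6-yl}-2-methoxy-3,5-dimethyl-4H-pyran-4-one | CC[C@@H](O)[C@H](C)/C=C(\C)[C@H]1[C@H](C)C(=O)[C@@]2(C)[C@@H]1[C@]2(C)c1oc(OC)c(C)c(=O)c1C | intermediate
21 | 2-methoxy-3,5-dimethyl-6-{(1S,3S,4R,5S,6S)-1,3,6-trimethyl-4-[(2E,4R)-4-methyl-5-oxohept-2-en-2-yl]-2-oxobicyclo[3.1.0]hexan-6-yl}-4H-pyran-4-one (CNP0216193.1) | CCC(=O)[C@H](C)/C=C(\C)[C@H]1[C@H](C)C(=O)[C@@]2(C)[C@@H]1[C@]2(C)c1oc(OC)c(C)c(=O)c1C | target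

**Totals**
Total step count: 10. Longest linear sequence: 6 steps (steps 1, 2, 4, 8, 9, 10; the pyrone branch, steps 5, 6, 7, 8, 9, 10, is equally long).

**Three steps most likely to fail**

Step 8. The cascade can fail by addition at the wrong acceptor site of 11, by scrambling of C14, or by poor conversion of the stabilised oxido-tetraene. Even when it works it gives no ring-face selection, so at most half the material is the wanted diastereomer. The fallback sets out from 16 and 8 and changes the order of bond formation so that the pyrone is attached to a substrate with only one acceptor site. Lithiated 16 (LiN(SiMe3)2, THF, −78 to 0 °C) is added to 8 with loss of methoxide to give the ethyl ketone 6-[(3E)-4-methyl-5-oxohept-3-en-2-yl]-2-methoxy-3,5-dimethyl-4H-pyran-4-one F1. Its dianion (LiN(iPr)2, 2.1 equiv) is phosphinylated at the ethyl CH2 with ClP(OEt)2 and oxidised with H2O2 to diethyl [(4E)-6-(6-methoxy-3,5-dimethyl-4-oxo-4H-pyran-2-yl)-4-methyl-3-oxohept-4-en-2-yl]phosphonate F2. Olefination of 7 with F2 (LiCl, DBU, MeCN) gives 17, which closes under the same amine base, and the route is rejoined at 18.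

Step 9. The type A rearrangement can lose to a 1,2-shift of the pyronyl group (aryl-type migration), to a crossed [2+2] with the side-chain alkene, or to secondary photolysis of the cyclopropyl ketone. The fallback sets out from 18 and uses the direct 9-siloxy analogue of the natural cyclohexadiene. TBSOTf (2.5 equiv) and Et3N in CH2Cl2 give the bis-silyl compound, the 9-(tert-butyldimethylsilyloxy)cyclohexa-1,3-diene (C7=C8, C9=C10) carrying a 15-O-TBS ether with C6, C11, C14 and C15 as in 18 F3. Irradiation (350 nm or sunlight) effects the same [σ2a+π2a] shift to the bicyclo[3.1.0]hex-2-ene silyl enol ether with 15-O-TBS and ring configuration as in 20 F4. TBAF/AcOH then KOtBu equilibration of C10 returns to 20.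

Step 2. Cross-metathesis to a trisubstituted enal next to an allylic branch can stall or consume catalyst. The fallback sets out from 5. Ozonolysis (O3, CH2Cl2, −78 °C; Me2S) gives (2S,3R)-3-hydroxy-2-methylpentanal F5, which is used crude in a Wittig reaction with Ph3P=C(CH3)CHO (toluene, 60 °C) to return to 7.

**Further compounds**
F1 | step 8 | 6-[(3E)-4-methyl-5-oxohept-3-en-2-yl]-2-methoxy-3,5-dimethyl-4H-pyran-4-one (racemic) | CCC(=O)/C(C)=C/C(C)c1oc(OC)c(C)c(=O)c1C
F2 | step 8 | diethyl [(4E)-6-(6-methoxy-3,5-dimethyl-4-oxo-4H-pyran-2-yl)-4-methyl-3-oxohept-4-en-2-yl]phosphonate (stereoisomer mixture) | CCOP(=O)(OCC)C(C)C(=O)/C(C)=C/C(C)c1oc(OC)c(C)c(=O)c1C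
F3 | step 9 | bis-TBS derivative of 18: 9-silyloxy cyclohexa-1,3-diene with 15-O-TBS, C6/C11/C14/C15 as in 18 | CC[C@@H](O[Si](C)(C)C(C)(C)C)[C@H](C)/C=C(\C)[C@H]1C(C)=C(O[Si](C)(C)C(C)(C)C)C(C)=C[C@@]1(C)c1oc(OC)c(C)c(=O)c1C
F4 | step 9 | bicyclo[3.1.0]hex-2-ene silyl enol ether with 15-O-TBS, ring configuration as in 20 | CC[C@@H](O[Si](C)(C)C(C)(C)C)[C@H](C)/C=C(\C)[C@H]1C(C)=C(O[Si](C)(C)C(C)(C)C)[C@@]2(C)[C@@H]1[C@]2(C)c1oc(OC)c(C)c(=O)c1C
F5 | step 2 | (2S,3R)-3-hydroxy-2-methylpentanal | CC[C@@H](O)[C@H](C)C=O
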